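## Structural features

The target consists of two trans-decalins (rings A/B and rings D/E) joined only by the C11–C12 ethano bridge between C9 and C13. The two halves are identical in constitution and configuration (equatorial hydroxyl at C3/C21, gem-dimethyl at C4/C22, trans ring fusion, angular methyl cis to the bridge carbon) except at one position: C8 is a ketone and C14 carries the exocyclic C27 methylene. The molecule is therefore a desymmetrised C2 dimer. Each half has four stereocentres (C3, C5, C10, C9 and C21, C17, C18, C13), with the quaternary C10 (C18) flanked by the tertiary C9 (C13) and C5 (C17). The fragile points are C9, which is α to the C8 ketone and epimerisable (the required equatorial bridge is the thermodynamic arrangement), the acid-sensitive exocyclic alkene, and the 1,6-relationship of C8 and C14 once both are carbonyls. The real difficulty is twofold: building C10 and C18 with the correct relationship to C9 and C13, and telling C8 from C14 in an otherwise symmetric framework. The key step exploits the fact that rings A and E each show the 3-oxygenated, 4,4-dimethyl, angular-methyl pattern left by annulation of a 2-methyl-3-alkylcyclohexanone (rings B and D) with ethyl vinyl ketone, so C1–C10/C4=C5 and C18–C19/C17=C22 can be made in both directions at once.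

## Logic of the disconnections

**20 ⇒ 18 + 19.** The C14=C27 bond is cut (carbonyl olefination in reverse). This reveals a C2-symmetric 8,14-dione whose halves are identical, which is what makes a two-directional synthesis possible. The demand on the forward step is that it stops after one of two equivalent, remote ketones; it is therefore statistical and relies on recycling of 18.

**18 ⇒ 16 (through 17).** No skeletal bond is cut; the C3–H and C21–H bonds are removed and the C8/C14 carbonyls are masked as dioxolanes. The four carbonyl carbons are thereby split into two pairs that are addressed at different times. The forward step must deliver hydride from the α face (equatorial alcohols) and unmask C8/C14 without disturbing C9/C13. These already carry the thermodynamic configuration, so no separate equilibration is planned.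

**16 ⇒ 14 + 4.** One C4–CH3 and one C22–CH3 bond are cut, together with C5–H and C17–H. Gem-dimethyl next to a ketone with a trans ring fusion is the retron of reductive alkylation of a 4-methyl enone. The gain is the loss of two stereocentres and exposure of the annulation retron in both halves. The forward step must protonate C5/C17 from the α face and trap the regiodefined enolates at C4/C22 before they equilibrate.

**14 ⇒ 8 + 2 × 10 (key).** C1–C10, C4=C5, C18–C19 and C17=C22 are cut. Rings A and E and both quaternary centres disappear, and a 30-carbon bis-octalone becomes a 20-carbon bis-cyclohexanone plus a five-carbon enone. The forward step must react at the methyl-bearing α-carbons (not at C6/C16), anti to the C9/C13 substituent, and at both ends of the molecule.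

**8 ⇒ 7.** Unsaturation is added at C11=C12, C6=C7 and C15=C16. The first is the metathesis retron. The ring alkenes are left over from the dienone starting material and, at the earlier stage, make C10/C18 the only enolisable positions. The forward hydrogenation must spare ketones and allylic ketals.

**7 ⇒ 2 × 6.** The C11=C12 bond is cut, halving the problem. The forward homodimerisation has to work on a vinyl group flanked by two substituted ring carbons while the ring enone stays out of the metathesis.

**6 ⇒ 3 + 4.** The C10–CH3 bond is cut. In 3 one α-carbon is vinylic and the γ-carbon is the quaternary ketal, so only C10 can be deprotonated; the position of the methyl group is fixed by structure, not by selectivity. The forward step must stop at mono-alkylation.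

**3 ⇒ 1 + 2.** The C9–C11 bond is cut (conjugate addition in reverse). This is the only step that creates absolute configuration; every other stereocentre is derived from C9/C13. The forward step must select one enantiotopic face and add only once to a substrate with two enone units.

## Other disconnections considered

**Alternative 1:** The cut is C9–C10 of ring B, a ring expansion in reverse. The substrate is the epoxy carbinol A1, in which C8 is a tertiary carbinol inside a cyclopentane fused to ring A (a hydrindane of Hajos–Parrish origin) and C9–C11 is a trans-epoxide. In the forward key step a Lewis acid such as BF3·OEt2 opens the epoxide at C9 while C10 migrates antiperiplanar from C8 to C9 with inversion, giving the β-hydroxy ketone A2.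
- In favour: the C8 ketone and the C9 configuration would arise in one stereospecific event. The two halves are different from the outset, so no statistical step is needed; on this point the alternative is better than the chosen plan. Migration of the more substituted carbon with ring expansion is a well-established behaviour of 2,3-epoxy alcohols.
- Against: two enantiopure bicyclic fragments must be made and joined (alkenyl addition to a neopentyl cyclopentanone, then an epoxidation whose diastereoselectivity decides C9). The trans-hydrindane is itself demanding, and C7 could migrate in competition. The 11-hydroxyl of A2 is superfluous; as a β-hydroxy ketone it invites dehydration or retro-aldol cleavage, and its removal costs two to three further steps.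
- Comparison: on structure it is superior in C8/C14 differentiation and equal in the quality of C9 control (stereospecific shift against thermodynamic preference). On mechanism it depends on one epoxide diastereomer, where the chosen plan depends on face selectivity in a Michael addition. On step economy it is much longer (two fragment syntheses, protecting groups, deoxygenation) than the eight steps below.

**Alternative 2:** The cuts are C9–C11 and C12–C13. In the forward key step the dimagnesium acetylide A4 adds to two molecules of the Wieland–Miescher-derived decalone A3 to give the C2-symmetric propargylic diol A5.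
- In favour: it is two-directional and C2-symmetric, equal to the chosen plan in this respect. Rings A and E with C3, C5 and C10 are secured before the coupling on well-studied chemistry, so the quaternary centres do not depend on an untried twofold annulation; on this point it is the better plan. The bridge comes from a trivial C2 reagent.
- Against: the carbonyl of A3 is flanked by the quaternary C10, so the addition is hindered and competes with enolisation, and the second addition of the alkoxide-bearing mono-acetylide should be slower still. A5 has oxygen at C9/C13 and none at C8/C14: dehydration, alkyne reduction, hydroboration–oxidation at C8/C14 and control of C9/C13 must follow. The end-game is still statistical, equal to the chosen plan.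
- Comparison: safer for the quaternary centres, weaker in functional-group placement (the chosen plan brings C8/C14 in already oxidised), and roughly twice as long.

**Alternative 3:** The cuts are C5–C10 and C8–C9. In the forward key step the triene A6 undergoes an intramolecular Diels–Alder reaction to give A7.
- In favour: rings A and B and four stereocentres (C5, C8, C9, C10) would form in one step. The regiochemistry is electronically matched (the silyloxy terminus C8 bonds to the α-carbon C9). The C8 oxygen arrives in place and the halves are differentiated; both points are better than the chosen plan.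
- Against: the dienophile is β,β-disubstituted (C10 carries methyl and the tether), so a quaternary centre must form in a sluggish cycloaddition that may need heat or Lewis acids poorly tolerated by the silyl dienol ether. Endo/exo and facial control rest on the remote C3 stereocentre. The C11 carbonyl must be removed afterwards and becomes part of a 1,3-dicarbonyl through C9 once C8 is oxidised. C6=C7 must be hydrogenated in the presence of C14=C27. A6 requires a long linear synthesis that includes a separate enantioselective route to the methylene decalin.
- Comparison: higher step-count efficiency in the key step itself and no statistical step, but less certain stereocontrol, extra redox corrections (C11, C6=C7) and a far longer overall sequence.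

Key step: step 5

Assumption: 1 is treated as a catalogue compound (it is the one-step oxidative ketalisation product of a commercial hydroquinone mono-ether).

Assumption: the facial sense of the rhodium catalyst with 1 is taken to follow that known for 2-cyclohexenone; if it proves opposite, (R)-BINAP is used and nothing else changes.

Remarks on the design:
- The configurations written for 14 were checked against 20 centre by centre (C9/C13 identical throughout, C10/C18 with methyl cis to the bridge); they are mutually consistent and need no correction.
- The route to 8 starts from the quinone monoketal and not from a saturated ketone. This avoids asking the rhodium catalyst to add to an α-methyl enone and fixes the site of methylation structurally.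
- The annulation is run through the 1-phenylethylamine imines, which react only at the more substituted α-carbon.
- The configuration at C10/C18 in 6, 7 and 8 is immaterial, because these carbons become enamine carbons in step 5.

## Steps

Step 1
Reactants: 1 1,4-dioxaspiro[4.5]deca-6,9-dien-8-one; 2 potassium vinyltrifluoroborate
Product: 3 (S)-10-ethenyl-1,4-dioxaspiro[4.5]dec-6-en-8-one
Conditions: [Rh(cod)Cl]2 (2.5 mol %), (S)-BINAP (6 mol %), Et3N, PhMe/H2O, 40 °C; 1 in excess (1.5–2 equiv)
Reagents that add atoms: potassium vinyltrifluoroborate 2, C=C[B-](F)(F)F.[K+]
Why: Asymmetric conjugate addition of an alkenylboron reagent catalysed by monovalent rhodium: the vinyl–rhodium species formed by transmetalation inserts one enantiotopic enone face of the symmetric dienone and water protonates the oxa-π-allyl rhodium; the β-carbon next to a dioxolane ketal is a tolerated position for this reaction type, (S)-BINAP is chosen because it delivers carbon groups to the corresponding face of 2-cyclohexenone (this sets C9), and the cheap dienone is kept in excess so that the product enone is not vinylated again.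

Step 2
Reactants: 3 (S)-10-ethenyl-1,4-dioxaspiro[4.5]dec-6-en-8-one; 4 iodomethane
Product: 6 (9R,10R)-10-ethenyl-9-methyl-1,4-dioxaspiro[4.5]dec-6-en-8-one, via lithium dienolate 5 (not isolated)
Conditions: LiN(iPr)2 (1.05 equiv), THF, −78 °C; MeI (1.5 equiv), −78 to −30 °C
Reagents that add atoms: iodomethane 4, CI
Why: Kinetic α'-deprotonation and C-alkylation of a cyclohexenone; C10 is the only enolisable position (the other α-carbon is vinylic, the γ-carbon is the quaternary ketal), so the methyl group can only enter next to C9, and it should enter trans to the vinyl group (the change of the C9 descriptor from S to R is a priority effect, not an inversion).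

Step 3
Reactants: 6 (9R,10R)-10-ethenyl-9-methyl-1,4-dioxaspiro[4.5]dec-6-en-8-one (two molecules)
Product: 7 10,10'-[(E)-ethene-1,2-diyl]bis[(9R,10R)-9-methyl-1,4-dioxaspiro[4.5]dec-6-en-8-one]
Conditions: second-generation Grubbs catalyst (5 mol %), CH2Cl2 (0.5 M), 40 °C, argon purge
Reagents that add atoms: none
Why: Homodimerising olefin cross-metathesis of the terminal vinyl groups, driven by loss of ethene; the unstrained, electron-poor ring enone should not take part, the alkene geometry is irrelevant because the bridge is hydrogenated next, and any minor enantiomer of 6 is diverted mainly into a separable meso-type diastereomer.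

Step 4
Reactants: 7 10,10'-[(E)-ethene-1,2-diyl]bis[(9R,10R)-9-methyl-1,4-dioxaspiro[4.5]dec-6-en-8-one]
Product: 8 6,6'-(ethane-1,2-diyl)bis[(6R,7R)-7-methyl-1,4-dioxaspiro[4.5]decan-8-one]
Conditions: H2 (1 atm), 10% Pd/C, EtOAc, rt
Reagents that add atoms: none
Why: Heterogeneous catalytic hydrogenation saturates the bridge alkene and both conjugated ring alkenes in one operation while ketones and dioxolanes remain; C9/C13 are not α to a carbonyl and cannot epimerise.

Step 5
Reactants: 8 6,6'-(ethane-1,2-diyl)bis[(6R,7R)-7-methyl-1,4-dioxaspiro[4.5]decan-8-one]; 9 (R)-1-phenylethylamine (recoverable auxiliary); 10 ethyl vinyl ketone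
Product: 14 C2-symmetric bis(4-methyl-Δ4-octalin-3-one) bis(ethylene ketal), via bis-imine 11 (not isolated), via bis-imine Michael adduct 12 (not isolated), via tetraketone 13 (not isolated)
Conditions: 9 (2.1 equiv), TsOH (1 mol %), PhMe, reflux, Dean–Stark; 10 (3 equiv), THF, 40 °C; AcOH/NaOAc buffer (pH 4.5), H2O/THF, rt; NaOMe, MeOH, 60 °C
Reagents that add atoms: ethyl vinyl ketone 10, CCC(=O)C=C
Why: Each ketone of 8 condenses with 9 to an imine; of its two secondary-enamine tautomers only the more substituted one (C5=C10 and C17=C18) adds to ethyl vinyl ketone, through a compact cyclic transition state in which the N–H proton passes to the α-carbon of the enone, so the new C1–C10 and C18–C19 bonds form at the methyl-bearing carbons; buffered hydrolysis frees the 1,5-diketones and NaOMe then effects the aldol condensation. The closest known reaction type is the Robinson annulation of 2-methylcyclohexanones with vinyl ketones run through their 1-phenylethylamine imines (Michael addition, then base-mediated aldol condensation); only its use at two sites of one molecule is untried. Rings A and E each close by a 6-(enolendo)-exo-trig aldol addition of the C4 (C22) enolate to the C5 (C17) carbonyl, followed by E1cB loss of water to the C4=C5 (C17=C22) enone. The new stereocentres are C10 and C18: the C9 (C13) substituent lies pseudoaxial to avoid allylic strain with the enamine methyl, so the enone adds to the opposite face and the angular methyl ends cis to the bridge carbon, and the (R)-auxiliary, whose own preference in 2-methylcyclohexanone imines is for the same sense, should reinforce this choice (matched pair). The step needs regioselectivity for C10/C18 over C6/C16, which the enamine mechanism secures, and facial selectivity, which substrate and auxiliary secure together; C9 and C13 cannot epimerise because C8 and C14 are still ketals, and the dioxolanes should tolerate pH 4–5 and methoxide.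

Step 6
Reactants: 14 C2-symmetric bis(4-methyl-Δ4-octalin-3-one) bis(ethylene ketal); 4 iodomethane
Product: 16 C2-symmetric bis(4,4-dimethyl-trans-decalin-3-one) bis(ethylene ketal), via dilithium bis-enolate 15 (not isolated)
Conditions: Li (6 equiv), NH3(l)/THF, tBuOH (2.0 equiv), −78 °C; isoprene (to discharge excess Li); MeI (10 equiv), −78 to −33 °C
Reagents that add atoms: iodomethane 4, CI
Why: Dissolving-metal reductive alkylation of each 4-methyl enone: two-electron reduction and protonation at C5 (C17) from the α face, anti to the angular methyl, gives the trans ring fusion and a regiodefined lithium enolate (C3=C4, C21=C22) that is C-methylated in situ to the gem-dimethyl ketone; ketals are inert to the conditions.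

Step 7
Reactants: 16 C2-symmetric bis(4,4-dimethyl-trans-decalin-3-one) bis(ethylene ketal)
Product: 18 26,27-dinor-8,14-dioxo-α-onocerin (C2-symmetric 3,21-dihydroxy-8,14-dione), via bis-ketal diol 17 (not isolated)
Conditions: NaBH4, MeOH/THF, 0 °C; then 2 M aq HCl, THF, rt
Reagents that add atoms: water, O
Why: Borohydride reduction of the 4,4-dimethyl-3-ketones by axial hydride delivery from the α face (the β face is screened by the axial C4 and angular methyls) should give the equatorial C3 and C21 alcohols; acidification destroys excess hydride before the dioxolanes open, then hydrolyses them to the C8/C14 ketones, and C9/C13, now enolisable, already carry the equatorial, thermodynamically preferred bridge.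

Step 8
Reactants: 18 26,27-dinor-8,14-dioxo-α-onocerin; 19 methyltriphenylphosphonium bromide
Product: 20 26-nor-8-oxo-α-onocerin
Conditions: 19 (1.1 equiv), KOtBu (1.05 equiv), THF/PhMe, 0 to 60 °C; recovered 18 recycled
Reagents that add atoms: methyltriphenylphosphonium bromide 19 (CH2 through its ylide), C[P+](c1ccccc1)(c1ccccc1)c1ccccc1.[Br-]
Why: Wittig methylenation with about one equivalent of ylide; the two ketones are equivalent and remote, so the mono-alkene should form as the main component of a statistical mixture from which the dione is recovered and the doubly methylenated by-product is separated; the ylide is a weaker base than an alkoxide, so the free hydroxyls are tolerated, and any enolisation at C9 returns the equatorial epimer.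

## Compound list

1 | 1,4-dioxaspiro[4.5]deca-6,9-dien-8-one (p-benzoquinone mono(ethylene ketal)) | O=C1C=CC2(C=C1)OCCO2 | starting material
2 | potassium vinyltrifluoroborate | C=C[B-](F)(F)F.[K+] | starting material
3 | (S)-10-ethenyl-1,4-dioxaspiro[4.5]dec-6-en-8-one (4,4-ethylenedioxy-5-vinylcyclohex-2-enone, vinyl on the future C9) | O=C1C=CC2(OCCO2)[C@H](C=C)C1 | intermediate
4 | iodomethane | CI | starting material
5 | lithium cross-conjugated dienolate of 3 (O–Li on C5, C5=C10, C9 unchanged) | [Li+].[O-]C1=C[C@@H](C=C)C2(OCCO2)C=C1 | intermediate (not isolated)
6 | (9R,10R)-10-ethenyl-9-methyl-1,4-dioxaspiro[4.5]dec-6-en-8-one (methyl trans to vinyl) | O=C1C=CC2(OCCO2)[C@H](C=C)[C@H]1C | intermediate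
7 | 10,10'-[(E)-ethene-1,2-diyl]bis[(9R,10R)-9-methyl-1,4-dioxaspiro[4.5]dec-6-en-8-one] | O=C1C=CC2(OCCO2)[C@H](/C=C/[C@@H]3[C@@H](C)C(=O)C=CC34OCCO4)[C@H]1C | intermediate
8 | 6,6'-(ethane-1,2-diyl)bis[(6R,7R)-7-methyl-1,4-dioxaspiro[4.5]decan-8-one] (C9–C13-bridged bis(2-methyl-4,4-ethylenedioxycyclohexanone), methyl trans to the bridge) | O=C1CCC2(OCCO2)[C@H](CC[C@@H]3[C@@H](C)C(=O)CCC34OCCO4)[C@H]1C | intermediate
9 | (R)-1-phenylethylamine | C[C@@H](N)c1ccccc1 | starting material
10 | ethyl vinyl ketone (pent-1-en-3-one) | CCC(=O)C=C | starting material
11 | bis-imine of 8 with 9 (C5=N and C17=N, N-substituent (R)-1-phenylethyl) | C[C@H](c1ccccc1)N=C1CCC2(OCCO2)[C@H](CC[C@@H]3[C@@H](C)C(=N[C@H](C)c4ccccc4)CCC34OCCO4)[C@H]1C | intermediate (not isolated)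
12 | bis-imine of 13 (3-oxopentyl groups on C10 and C18, methyl cis to the bridge) | CCC(=O)CC[C@]1(C)[C@@H](CC[C@H]2C3(OCCO3)CCC(=N[C@H](C)c3ccccc3)[C@]2(C)CCC(=O)CC)C2(OCCO2)CCC1=N[C@H](C)c1ccccc1 | intermediate (not isolated)
13 | tetraketone: 8 carrying a 3-oxopentyl group at C10 and at C18, angular methyl cis to the bridge carbon | CCC(=O)CC[C@]1(C)[C@@H](CC[C@H]2C3(OCCO3)CCC(=O)[C@]2(C)CCC(=O)CC)C2(OCCO2)CCC1=O | intermediate (not isolated)
14 | C2-symmetric bis(4-methyl-Δ4-octalin-3-one) bis(ethylene ketal): 3,21-dioxo, C4=C5 and C17=C22, one methyl each on C4 and C22, dioxolanes on C8 and C14, angular methyls on C10 and C18 cis to the bridge (9R,10R,13R,18R) | O=C1CC[C@]2(C)[C@@H](CC[C@H]3C4(OCCO4)CCC5=C(C)C(=O)CC[C@]35C)C6(OCCO6)CCC2=C1C | intermediate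
15 | dilithium bis-enolate (O–Li on C3 and C21, C3=C4 and C21=C22, H-5 and H-17 trans to the angular methyls) | C12(OCCO1)CC[C@H]3C(C)=C([O-])CC[C@]3(C)[C@H]2CC[C@H]2C4(OCCO4)CC[C@H]5C(C)=C([O-])CC[C@]25C.[Li+].[Li+] | intermediate (not isolated)
16 | C2-symmetric bis(4,4-dimethyl-trans-decalin-3-one) bis(ethylene ketal) (3,21-dione, dioxolanes on C8 and C14) | C12(OCCO1)CC[C@H]3C(C)(C)C(=O)CC[C@]3(C)[C@H]2CC[C@H]2C4(OCCO4)CC[C@H]5C(C)(C)C(=O)CC[C@]25C | intermediate
17 | bis-ketal diol (3,21-diol of 16, both hydroxyls equatorial and cis to the angular methyls) | C12(OCCO1)CC[C@H]3C(C)(C)[C@@H](O)CC[C@]3(C)[C@H]2CC[C@H]2C4(OCCO4)CC[C@H]5C(C)(C)[C@@H](O)CC[C@]25C | intermediate (not isolated)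
18 | 26,27-dinor-8,14-dioxo-α-onocerin (C2-symmetric 3,21-dihydroxy-8,14-dione) | O=C1CC[C@H]2C(C)(C)[C@@H](O)CC[C@]2(C)[C@H]1CC[C@H]1C(=O)CC[C@H]2C(C)(C)[C@@H](O)CC[C@]12C | intermediate
19 | methyltriphenylphosphonium bromide | C[P+](c1ccccc1)(c1ccccc1)c1ccccc1.[Br-] | starting material
20 | 26-nor-8-oxo-α-onocerin (3S,5R,9R,10S,13S,17R,18R,21S) | C=C1CC[C@H]2C(C)(C)[C@@H](O)CC[C@]2(C)[C@H]1CC[C@H]1C(=O)CC[C@H]2C(C)(C)[C@@H](O)CC[C@]12C | target

## Step count and risk

Total step count: 8. Longest linear sequence: 8 steps (1 to 20; the dimerisation in step 3 joins two molecules of the same intermediate).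

**Step 5 (key step).** The most likely failure is incomplete reaction at the second site together with erosion of facial selectivity at the congested C10/C18. The enamine carbon is flanked by the C9 methine and the C8 ketal, and one dioxolane oxygen is syn-axial to the incoming chain. Because both ends must react correctly, any per-site shortfall is squared. Partial ketal loss during imine hydrolysis is a second concern. Fallback: set out from 7, in which C10–H and C18–H are the only enolisable positions. Double deprotonation with LiN(iPr)2 and Michael addition of the dienolates to 2-(trimethylsilyl)pent-1-en-3-one would give the bis-adduct F1. Hydrogenation (H2, Pd/C) would give the saturated bis(α-silyl 1,5-diketone) F2. NaOMe in MeOH would remove silicon and close rings A and E, returning to the route at 14. The same four bonds are formed; regiochemistry is then enforced by structure.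

**Step 1.** The most likely failures are loss of mono-selectivity (a second vinylation of the product enone, which the catalyst also recognises) and acid-induced aromatisation with loss of the ketal. The facial sense is predicted only by analogy. Fallback: set out from 1. Conjugate hydride reduction with one equivalent of LiBH(sBu)3 would give 1,4-dioxaspiro[4.5]dec-6-en-8-one F3, which has a single enone. The same rhodium-catalysed vinylation would give (S)-6-ethenyl-1,4-dioxaspiro[4.5]decan-8-one F4. Kinetic enolisation away from the substituted side (LiN(iPr)2, TMSCl) would give the trimethylsilyl enol ether F5, and Saegusa oxidation with Pd(OAc)2 in MeCN would return to the route at 3.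

**Step 3.** The most likely failure is slow homodimerisation with catalyst decay, because the vinyl group sits between the spiro-ketal carbon and the methyl-bearing carbon. Fallback: set out from 3, whose vinyl group has one less neighbouring substituent. Metathesis there would give the unmethylated (E)-bridged bis-enone F6, and double α'-methylation (LiN(iPr)2, then MeI; again only C10/C18 can be deprotonated) would return to the route at 7.

**Step 6.** The most likely failures are proton transfer to the enolate before alkylation (loss of one of the new methyl groups), enolate equilibration with over-alkylation at C2/C20, and incomplete reduction at one end; each is counted twice. Fallback: set out from 14. Deconjugative methylation (KOtBu, tBuOH, MeI) would give the bis(4,4-dimethyl-Δ5-3-ketone) bis-ketal F7. Hydrogenation (H2, Pd/C, EtOAc) from the α face, opposite the angular methyl, would then set the trans ring fusion and return to the route at 16.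

**Step 8.** The most likely failures are over-olefination at the second, equivalent ketone and low conversion through enolisation of the hindered C8/C14 ketones, so the product is obtained only as part of a statistical mixture. Fallback: set out from 17 (isolated by a neutral work-up of the reduction). Partial hydrolysis (PPTS, aqueous acetone) would give the mono-ketal keto-diol F8, with 17 and 18 recycled. Excess Ph3P=CH2 could then be used to drive the single ketone to the mono-ketal methylene diol F9 without risk of double olefination. Brief mild hydrolysis (PPTS, aqueous acetone) would return to the route at 20.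

## Further compounds

F1 | step 5 | bis-adduct of 7 with 2-(trimethylsilyl)pent-1-en-3-one (3-oxo-2-trimethylsilylpentyl groups on C10 and C18, ring enones and bridge alkene retained) | CCC(=O)C([Si](C)(C)C)C[C@]1(C)[C@@H](/C=C/[C@H]2C3(OCCO3)C=CC(=O)[C@]2(C)CC([Si](C)(C)C)C(=O)CC)C2(OCCO2)C=CC1=O
F2 | step 5 | saturated bis(α-trimethylsilyl 1,5-diketone) (13 with trimethylsilyl on C2 and C20) | CCC(=O)C([Si](C)(C)C)C[C@]1(C)[C@@H](CC[C@H]2C3(OCCO3)CCC(=O)[C@]2(C)CC([Si](C)(C)C)C(=O)CC)C2(OCCO2)CCC1=O
F3 | step 1 | 1,4-dioxaspiro[4.5]dec-6-en-8-one | O=C1C=CC2(CC1)OCCO2
F4 | step 1 | (S)-6-ethenyl-1,4-dioxaspiro[4.5]decan-8-one | O=C1CCC2(OCCO2)[C@H](C=C)C1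
F5 | step 1 | kinetic trimethylsilyl enol ether of F4 (C5=C6, remote from the vinyl-bearing carbon) | C[Si](C)(C)OC1=CCC2(OCCO2)[C@H](C=C)C1
F6 | step 3 | (E)-ethene-1,2-diyl-bridged dimer of 3 (7 without the two methyl groups) | O=C1C=CC2(OCCO2)[C@H](/C=C/[C@@H]3CC(=O)C=CC34OCCO4)C1
F7 | step 6 | bis(4,4-dimethyl-Δ5-3-ketone) bis(ethylene ketal) (C5=C6 and C16=C17) | C12(OCCO1)CC=C3C(C)(C)C(=O)CC[C@]3(C)[C@H]2CC[C@H]2C4(OCCO4)CC=C5C(C)(C)C(=O)CC[C@]25C
F8 | step 8 | mono-ketal keto-diol (one dioxolane of 17 hydrolysed) | C12(OCCO1)CC[C@H]3C(C)(C)[C@@H](O)CC[C@]3(C)[C@H]2CC[C@H]2C(=O)CC[C@H]4C(C)(C)[C@@H](O)CC[C@]24C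
F9 | step 8 | mono-ketal methylene diol (ethylene ketal of 20) | C12(OCCO1)CC[C@H]3C(C)(C)[C@@H](O)CC[C@]3(C)[C@H]2CC[C@H]2C(=C)CC[C@H]4C(C)(C)[C@@H](O)CC[C@]24C
A1 | alternative 1 | C9,C11-epoxy C8-carbinol with a hydrindane in place of rings A/B (bis-silyl ether) | C=C1CC[C@H]2C(C)(C)[C@@H](O[Si](C)(C)C(C)(C)C)CC[C@]2(C)[C@H]1C[C@@H]1O[C@H]1[C@]1(O)CC[C@H]2C(C)(C)[C@@H](O[Si](C)(C)C(C)(C)C)CC[C@]12C
A2 | alternative 1 | 11-hydroxy bis-silyl ether of the target | C=C1CC[C@H]2C(C)(C)[C@@H](O[Si](C)(C)C(C)(C)C)CC[C@]2(C)[C@H]1C[C@H](O)[C@H]1C(=O)CC[C@H]2C(C)(C)[C@@H](O[Si](C)(C)C(C)(C)C)CC[C@]12C
A3 | alternative 2 | Wieland–Miescher-derived 3-silyloxy-4,4,10-trimethyl-trans-decal-9-one | O=C1CCC[C@H]2C(C)(C)[C@@H](O[Si](C)(C)C(C)(C)C)CC[C@]12C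
A4 | alternative 2 | acetylene bis(magnesium bromide) | Br[Mg]C#C[Mg]Br
A5 | alternative 2 | C2-symmetric C9,C13-diol with a C11≡C12 bridge | O[C@@]1(C#C[C@]2(O)CCC[C@H]3C(C)(C)[C@@H](O[Si](C)(C)C(C)(C)C)CC[C@]23C)CCC[C@H]2C(C)(C)[C@@H](O[Si](C)(C)C(C)(C)C)CC[C@]12C
A6 | alternative 3 | triene: (E,E)-1-triethylsilyloxydiene C5–C8 tethered through C4–C1 to the (E)-enone C9=C10–C11(=O) carrying the methylene decalin | CC[Si](CC)(CC)O/C=C/C=C/C(C)(C)[C@@H](O[Si](C)(C)C(C)(C)C)CC/C(C)=C/C(=O)C[C@H]1C(=C)CC[C@H]2C(C)(C)[C@@H](O[Si](C)(C)C(C)(C)C)CC[C@]12C
A7 | alternative 3 | 11-oxo-6-ene-8-silyl ether of the protected target skeleton | CC[Si](CC)(CC)O[C@H]1C=C[C@H]2C(C)(C)[C@@H](O[Si](C)(C)C(C)(C)C)CC[C@]2(C)[C@H]1C(=O)C[C@H]1C(=C)CC[C@H]2C(C)(C)[C@@H](O[Si](C)(C)C(C)(C)C)CC[C@]12C
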